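The earlier runs and the new flask are calculated with made-up constants; the scatter is artificial.

Slowness late in the run is what the quick number has to get right. The hunch of a long tail stands in the readings, so the reckoning below is done on the fraction of Z left, not on G made.

| flask | Z | X | remark | time |
|---|---|---|---|---|
| grey | 0.074 M | 2 equiv | run made earlier |  |
| blue | 0.17 M | 2 equiv | run made earlier |  |
| ochre | 0.11 M | 4 equiv | run made earlier |  |
| flask | 0.11 M | 2.00 equiv |  | 50 min |

| run | time / min | G / % |
|---|---|---|
| grey | 4.00 | 24.9 |
| grey | 8.00 | 37.1 |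
| grey | 12.0 | 43.6 |
| grey | 15.0 | 48.0 |
| grey | 20.0 | 51.3 |
| grey | 25.0 | 55.4 |
| grey | 30.0 | 57.9 |
| blue | 4.00 | 47.8 |
| blue | 8.00 | 59.6 |
| blue | 12.0 | 65.2 |
| blue | 15.0 | 68.2 |
| blue | 20.0 | 70.9 |
| blue | 25.0 | 73.4 |
| blue | 30.0 | 75.0 |
| ochre | 2.50 | 42.8 |
| ochre | 5.00 | 56.1 |
| ochre | 8.00 | 64.9 |
| ochre | 15.0 | 75.0 |
| ochre | 30.0 | 81.9 |

(readings scatter by 0.5 percentage points)

* amount of G in percent of the Z charged, at 10 min, 25 min and 50 min

- a reading or a percentage of G counts all its forms, free or not

From 15.0 min to 30.0 min the time doubles. That doubling multiplies the Z left by 0.810 in the grey run, by 0.786 in the blue run and by 0.724 in the ochre run. Grey and blue share the flask's equivalents of X, and on ln c_Z the flask stands 0.477 of the way from grey to blue. So the flask gets 0.798 as its doubling factor, the number that multiplies the fraction of Z left when the time doubles late in a run.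

The same position puts the Z left in the flask at 25 min at 36.0%, which is G of 64.0%. Assuming the factor holds for one more doubling, Z left at 50 min is 28.8%, so my own reckoning gives G of 71.2%.

The forecast says 51%, 64% and 69.5%, with the words “I interpolate between them on second-order time”. At 50 min it stands 1.7 percentage points lower than my reckoning.

The flask gives 51.6%, 64.8% and 72.6%, and the forecast held.

    Z + X → G, rate k1*[Z]^1.5*[X] (k = 0.0420 /M^1.5/s)
    2 X → E (k = 0.00390 /M/s)
    X + G ⇌ J, settled at all times (K = 77.0 /M)
    G → Q (k = 1.60 × 10⁻⁶ /s)

From 25 min to 50 min the flask's factor came to 0.774, against the carried 0.798. The ochre charge is this flask with twice the X. Its factor 0.724 takes the 18.1% of Z left at 30.0 min on to G of 85.7% at 50 min, and that flask gives 85.3%. In the flask at 4.17 min, X was going to G at 0.99 times the rate at which it was going to E. At 50 min the flask held free X at 16.0% of the Z charged and J at 41.7%, so free and bound X together came to 57.7%, more than Z at 27%.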